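**Retrosynthetic overview**
- The quinone is made last, by oxidative demethylation of a ring-B p-methoxyphenol (2'-OH, 5'-OMe).
- The C3–aryl bond and the pyran ring come from a (2,3-dihydrobenzofuran-3-yl)methyl mesylate and 2,3,4,5-tetramethoxyphenol: ionisation gives a phenonium ion, the arene opens it at C3, and the furan ring grows into the pyran ring (the A-ring carbon shifts from C3 to the exocyclic CH2, which becomes C4).
- Enabling feature: C4a of ring A is para to the C7 methoxy group and ortho to O1, so it bridges readily; C4 is a bare CH2 and C3 the only stereocentre; ring B is fully substituted, so its phenol precursor has a single free carbon.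
- The dihydrobenzofuran comes from Parham cyclisation of an (R)-glycidyl aryl ether (chiral-pool stereocentre, relayed through two inversions); both arenes come from 2,3,4-trimethoxyphenol.
- Ring order: rings A and B are bought; furan ring (step 3), then pyran ring by expansion (step 7), then quinone (step 8).

Key step: step 7

Remark: the stereocentre of the target (C3 of the chroman) is read as (S), with C2 > quinonyl carbon > C4 > H; 2,3,4-trimethoxyphenol and (R)-glycidyl 3-nitrobenzenesulfonate are taken as catalogue compounds.

**Step 1**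
Reactants: 1 2,3,4-trimethoxyphenol
Product: 2 6-bromo-2,3,4-trimethoxyphenol
Conditions: NBS (1.0 equiv), i-Pr2NH (10 mol %), CH2Cl2, −40 → 0 °C
Reagents that add atoms: N-bromosuccinimide, O=C1CCC(=O)N1Br
Why: Electrophilic aromatic bromination in which the free OH is the strongest director, its para position is blocked by OMe, and the amine-mediated NBS protocol should deliver bromine to the only free ortho carbon (C6), which is also para to the 3-OMe.

**Step 2**
Reactants: 2 6-bromo-2,3,4-trimethoxyphenol; 3 (R)-glycidyl 3-nitrobenzenesulfonate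
Product: 4 (2R)-2-[(6-bromo-2,3,4-trimethoxyphenoxy)methyl]oxirane
Conditions: K2CO3, DMF, 25 °C
Reagents that add atoms: none
Why: Williamson etherification by direct SN2 displacement of the nosylate at the primary carbon, which leaves the epoxide stereocentre untouched, so (R)-3 should give (R)-4.

**Step 3**
Reactants: 4 (2R)-2-[(6-bromo-2,3,4-trimethoxyphenoxy)methyl]oxirane
Product: 6 [(3S)-5,6,7-trimethoxy-2,3-dihydro-1-benzofuran-3-yl]methanol, via aryllithium 5 (not isolated)
Conditions: t-BuLi (2.1 equiv), THF, −78 → −20 °C; then H2O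
Reagents that add atoms: none
Why: Parham cycloalkylation in which bromine–lithium exchange outruns attack on the epoxide and aryllithium 5 then opens the epoxide in the favoured 5-exo-tet mode at the internal carbon with inversion, which sets C3 of the dihydrobenzofuran as (S) from the (R)-epoxide.

**Step 4**
Reactants: 6 [(3S)-5,6,7-trimethoxy-2,3-dihydro-1-benzofuran-3-yl]methanol
Product: 7 [(3R)-5,6,7-trimethoxy-2,3-dihydro-1-benzofuran-3-yl]methyl methanesulfonate
Conditions: MsCl, Et3N, CH2Cl2, 0 °C; used without storage
Reagents that add atoms: methanesulfonyl chloride, CS(=O)(=O)Cl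
Why: Standard sulfonylation of a primary alcohol that does not touch the stereocentre; the descriptor changes to (R) only because CH2OMs now outranks C2.

**Step 5**
Reactants: 1 2,3,4-trimethoxyphenol
Product: 8 1,2,3,4-tetramethoxybenzene
Conditions: MeI, K2CO3, acetone, reflux
Reagents that add atoms: iodomethane, CI
Why: Williamson O-methylation of the phenoxide.

**Step 6**
Reactants: 8 1,2,3,4-tetramethoxybenzene
Product: 11 2,3,4,5-tetramethoxyphenol, via aryllithium 9 (not isolated), via dimethyl arylboronate 10 (not isolated)
Conditions: n-BuLi, TMEDA, THF, 0 °C; B(OMe)3, −78 °C → rt; H2O2, AcOH, 0 °C → rt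
Reagents that add atoms: hydrogen peroxide, OO
Why: Directed ortho-metalation next to OMe (the two free positions are equivalent), borylation of aryllithium 9 and oxidative 1,2-shift of the aryl group from boron to oxygen in boronate 10 should give the phenol with a single free ring carbon.

**Step 7**
Reactants: 7 [(3R)-5,6,7-trimethoxy-2,3-dihydro-1-benzofuran-3-yl]methyl methanesulfonate; 11 2,3,4,5-tetramethoxyphenol
Product: 13 2,3,4,5-tetramethoxy-6-[(3S)-6,7,8-trimethoxy-3,4-dihydro-2H-chromen-3-yl]phenol, via phenonium ion 12 (not isolated)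
Conditions: 11 (3 equiv), (CF3)2CHOH (HFIP), 25 → 50 °C, argon
Reagents that add atoms: none
Why: Proposed new method: ionisation of the primary mesylate in HFIP should be assisted by the A-ring carbon C3a (para to the 6-OMe, ortho to the ring oxygen), which bridges to the CH2 and gives phenonium ion 12 without a free primary cation; the only free ring carbon of 11 (ortho to its OH) then attacks C3 of 12 anti to the breaking C3–C3a bond, so that the aryl carbon ends up on the former CH2 (1,2-aryl shift), the furan ring becomes the pyran ring and the C3–aryl bond is formed in the same event. The closest known reaction types are the aryl-assisted solvolytic ring expansion of benzocycloalkenylmethyl sulfonates and the stereospecific Friedel–Crafts arylation of β-aryl alcohols and epoxides through phenonium ions in HFIP, which have not been combined in a ring-expanding, enantiospecific arylation of a dihydrobenzofuran. No ring is closed by a new ring bond apart from the transient cyclopropane of 12 (3-exo-tet, Ar1-3 participation); the six-membered ring arises by migration of C3a from C3 to the exocyclic carbon, which becomes C4. The single stereocentre C3 is controlled by the substrate: it is inverted once in the SN2-like opening of 12, so (R)-7 should give (3S)-13, and an open cation at C3 (secondary and β to oxygen) is too poor to compete and racemise it. The step needs attack at C3 and not at the CH2 of 12, which relief of the bicyclo[3.1.0] strain and the usual opening of unsymmetrical phenonium ions at the more substituted carbon should secure, and it needs C- and not O-alkylation of 11, which is secured because an aryl chroman-3-yl ether re-ionises to 12 under the methanesulfonic acid released whereas the C–C bond does not. Internal return of mesylate to C3 only gives the chroman-3-yl mesylate, which re-forms 12 with the same facial sense, excess 11 outruns self-alkylation of ring A, and the strong participation of the tetra-oxygenated ring outruns the 1,2-hydride shift that would lead to a 3-methylbenzofuran.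

**Step 8**
Reactants: 13 2,3,4,5-tetramethoxy-6-[(3S)-6,7,8-trimethoxy-3,4-dihydro-2H-chromen-3-yl]phenol
Product: 14 2,3,5-trimethoxy-6-[(3S)-6,7,8-trimethoxy-3,4-dihydro-2H-chromen-3-yl]cyclohexa-2,5-diene-1,4-dione
Conditions: PhI(OAc)2 (1.1 equiv), MeCN/H2O (2:1), 0 °C
Reagents that add atoms: water, O
Why: Hypervalent-iodine oxidation of a p-methoxyphenol, in which ligand exchange at the phenol oxygen, attack of water at the para carbon and loss of methanol should give the p-quinone, while the fully etherified ring A is not oxidised under these conditions and C3 is not touched.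

**Compound list**
1 | 2,3,4-trimethoxyphenol | COc1ccc(O)c(OC)c1OC | starting material
2 | 6-bromo-2,3,4-trimethoxyphenol | COc1cc(Br)c(O)c(OC)c1OC | intermediate
3 | (R)-glycidyl 3-nitrobenzenesulfonate | O=S(=O)(OC[C@H]1CO1)c1cccc([N+](=O)[O-])c1 | starting material
4 | (2R)-2-[(6-bromo-2,3,4-trimethoxyphenoxy)methyl]oxirane | COc1cc(Br)c(OC[C@H]2CO2)c(OC)c1OC | intermediate
5 | {3,4,5-trimethoxy-2-[(2R)-oxiran-2-ylmethoxy]phenyl}lithium | COc1cc([Li])c(OC[C@H]2CO2)c(OC)c1OC | intermediate
6 | [(3S)-5,6,7-trimethoxy-2,3-dihydro-1-benzofuran-3-yl]methanol | OC[C@H]1COc2c1cc(OC)c(OC)c2OC | intermediate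
7 | [(3R)-5,6,7-trimethoxy-2,3-dihydro-1-benzofuran-3-yl]methyl methanesulfonate | CS(=O)(=O)OC[C@H]1COc2c1cc(OC)c(OC)c2OC | intermediate
8 | 1,2,3,4-tetramethoxybenzene | COc1ccc(OC)c(OC)c1OC | intermediate
9 | (2,3,4,5-tetramethoxyphenyl)lithium | [Li]c1cc(OC)c(OC)c(OC)c1OC | intermediate
10 | dimethyl (2,3,4,5-tetramethoxyphenyl)boronate | COB(OC)c1cc(OC)c(OC)c(OC)c1OC | intermediate
11 | 2,3,4,5-tetramethoxyphenol | COc1cc(O)c(OC)c(OC)c1OC | intermediate
12 | phenonium ion from 7 (spiro-cyclopropane arenium cation in which C3a is bonded to C3 and to the former CH2OMs carbon; drawn as the 6-methoxy oxocarbenium resonance form) | C[O+]=C1C(OC)=C[C@]23C[C@H]2COC3=C1OC | intermediate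
13 | 2,3,4,5-tetramethoxy-6-[(3S)-6,7,8-trimethoxy-3,4-dihydro-2H-chromen-3-yl]phenol | COc1c(O)c([C@H]2COc3c(cc(OC)c(OC)c3OC)C2)c(OC)c(OC)c1OC | intermediate
14 | 2,3,5-trimethoxy-6-[(3S)-6,7,8-trimethoxy-3,4-dihydro-2H-chromen-3-yl]cyclohexa-2,5-diene-1,4-dione | COC1=C(OC)C(=O)C([C@H]2COc3c(cc(OC)c(OC)c3OC)C2)=C(OC)C1=O | target

**Totals**
Total step count: 8. Longest linear sequence: 6 (steps 1, 2, 3, 4, 7, 8).

**Steps most likely to fail**

Step 7 (Proposed new method). The risks are attack of the hindered arene at the primary carbon of the phenonium ion (no ring expansion), O-alkylation of the phenol without return, or a 1,2-hydride shift with aromatisation to a benzofuran. The fallback uses known chemistry, sets out from 7 and comes back at 13; the pyran ring still arises by ring expansion, but the stereocentre is then set by a catalyst.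
- Mesylate 7 is solvolysed in buffered aqueous trifluoroethanol (2,6-lutidine, 50 °C), the aryl-assisted ring expansion with a small oxygen nucleophile, to (3R)-6,7,8-trimethoxychroman-3-ol F1.
- Dess–Martin oxidation gives 6,7,8-trimethoxychroman-3-one F2, and LiHMDS/PhNTf2 (THF, −78 °C) gives the conjugated enol triflate 6,7,8-trimethoxy-2H-chromen-3-yl trifluoromethanesulfonate F3.
- In parallel, phenol 11 is protected (MOMCl, i-Pr2NEt) as 1,2,3,4-tetramethoxy-5-(methoxymethoxy)benzene F4. Ortho-lithiation (n-BuLi, THF, 0 °C) and i-PrOBpin then give 2-[2,3,4,5-tetramethoxy-6-(methoxymethoxy)phenyl]-4,4,5,5-tetramethyl-1,3,2-dioxaborolane F5.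
- Suzuki–Miyaura coupling of F3 with F5 (Pd(OAc)2/SPhos, K3PO4, toluene/H2O) gives 6,7,8-trimethoxy-3-[2,3,4,5-tetramethoxy-6-(methoxymethoxy)phenyl]-2H-chromene F6.
- Ir-catalysed asymmetric hydrogenation (chiral P,N ligand, H2, CH2Cl2) should give (3S)-6,7,8-trimethoxy-3-[2,3,4,5-tetramethoxy-6-(methoxymethoxy)phenyl]chroman F7, and HCl in MeOH removes the MOM group to give 13.

Step 1. The risks are bromination at C5 (para to the 2-OMe) instead of C6, and over-oxidation of the electron-rich phenol to a quinone. The fallback sets out from 1 and comes back at 2.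
- Phenol 1 is protected (MOMCl, i-Pr2NEt) as 1,2,3-trimethoxy-4-(methoxymethoxy)benzene F8.
- Directed ortho-metalation next to the stronger OMOM director (n-BuLi, THF, 0 °C) and quenching with BrCF2CF2Br give 1-bromo-3,4,5-trimethoxy-2-(methoxymethoxy)benzene F9.
- HCl in MeOH gives 2.

Step 3. The risks are 6-endo opening at the terminal epoxide carbon, and intermolecular attack of the organolithium species on the epoxide. The fallback sets out from 2 and comes back at 6; it builds the furan ring by carbopalladation and sets C3 by catalysis.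
- Phenol 2 is alkylated with propargyl bromide (K2CO3, acetone) to 1-bromo-3,4,5-trimethoxy-2-(prop-2-yn-1-yloxy)benzene F10.
- Pd-catalysed 5-exo-dig cyclisation with hydride capture (Pd(PPh3)4, HCO2Na, DMF, 80 °C) gives 5,6,7-trimethoxy-3-methylidene-2,3-dihydro-1-benzofuran F11.
- Cobalt-catalysed enantioselective hydroboration of this 1,1-disubstituted styrene-type alkene with HBpin (chiral iminopyridine-oxazoline ligand, enantiomer chosen for the required sense) should give 2-{[(3R)-5,6,7-trimethoxy-2,3-dihydro-1-benzofuran-3-yl]methyl}-4,4,5,5-tetramethyl-1,3,2-dioxaborolane F12.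
- NaBO3 oxidation gives 6.

**Further compounds**
F1 | step 7 | (3R)-6,7,8-trimethoxychroman-3-ol | O[C@H]1COc2c(cc(OC)c(OC)c2OC)C1
F2 | step 7 | 6,7,8-trimethoxychroman-3-one | O=C1COc2c(cc(OC)c(OC)c2OC)C1
F3 | step 7 | 6,7,8-trimethoxy-2H-chromen-3-yl trifluoromethanesulfonate | O=S(=O)(OC1=Cc2cc(OC)c(OC)c(OC)c2OC1)C(F)(F)F
F4 | step 7 | 1,2,3,4-tetramethoxy-5-(methoxymethoxy)benzene | COCOc1cc(OC)c(OC)c(OC)c1OC
F5 | step 7 | 2-[2,3,4,5-tetramethoxy-6-(methoxymethoxy)phenyl]-4,4,5,5-tetramethyl-1,3,2-dioxaborolane | COCOc1c(B2OC(C)(C)C(C)(C)O2)c(OC)c(OC)c(OC)c1OC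
F6 | step 7 | 6,7,8-trimethoxy-3-[2,3,4,5-tetramethoxy-6-(methoxymethoxy)phenyl]-2H-chromene | COCOc1c(C2=Cc3cc(OC)c(OC)c(OC)c3OC2)c(OC)c(OC)c(OC)c1OC
F7 | step 7 | (3S)-6,7,8-trimethoxy-3-[2,3,4,5-tetramethoxy-6-(methoxymethoxy)phenyl]chroman | COCOc1c([C@H]2COc3c(cc(OC)c(OC)c3OC)C2)c(OC)c(OC)c(OC)c1OC
F8 | step 1 | 1,2,3-trimethoxy-4-(methoxymethoxy)benzene | COCOc1ccc(OC)c(OC)c1OC
F9 | step 1 | 1-bromo-3,4,5-trimethoxy-2-(methoxymethoxy)benzene | COCOc1c(Br)cc(OC)c(OC)c1OC
F10 | step 3 | 1-bromo-3,4,5-trimethoxy-2-(prop-2-yn-1-yloxy)benzene | C#CCOc1c(Br)cc(OC)c(OC)c1OC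
F11 | step 3 | 5,6,7-trimethoxy-3-methylidene-2,3-dihydro-1-benzofuran | C=C1COc2c1cc(OC)c(OC)c2OC
F12 | step 3 | 2-{[(3R)-5,6,7-trimethoxy-2,3-dihydro-1-benzofuran-3-yl]methyl}-4,4,5,5-tetramethyl-1,3,2-dioxaborolane | CC1(C)OB(C[C@H]2COc3c2cc(OC)c(OC)c3OC)OC1(C)C
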